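**Assumption:** the target SMILES has no stereocentre and no stereogenic double bond, so the molecule is achiral. "Single enantiomer" therefore needs no stereocontrol and no step creates or can scramble a stereocentre.

## Retrosynthetic overview

1. The first-choice disconnection (aspidinol + formaldehyde, methylene bridge last) is deliberately not used; the monomer aspidinol never appears.
2. Target 8 ⇒ two-directional endgame on a preformed diarylmethane: twofold Friedel–Crafts butanoylation and fourfold chelation-controlled O-demethylation of core 5, in one pot.
3. Core 5 ⇒ twofold C(sp2)–C(sp3) Suzuki coupling of aryl bromide 3 with CH2(Bpin)2. The bridge carbon is a nucleophilic gem-diboryl linchpin, the reverse polarity of formaldehyde.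
4. Bromide 3 ⇒ ring bromination of commercial 2,4,6-trimethoxytoluene 1.
5. No rings are formed: both benzene rings are bought in 1. The OH/OMe pattern is set by which methyl ethers sit ortho to the new ketones.

## Route

**Step 1**
Reactants: 1, 2,4,6-trimethoxytoluene; 2, N-bromosuccinimide
Product: 3, 2-bromo-1,3,5-trimethoxy-4-methylbenzene (3-bromo-2,4,6-trimethoxytoluene; achiral)
Conditions: NBS (1.0 equiv), MeCN, 0 °C → rt, dark
Reagents that add atoms: N-bromosuccinimide, O=C1CCC(=O)N1Br (Br)
Why: Electrophilic aromatic bromination (SEAr); the two open ring positions of 1 are equivalent and activated by three OMe groups, polar non-radical conditions leave the benzylic CH3 alone, and the monobromide is less reactive than 1, so one equivalent stops at 3.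

**Step 2**
Reactants: 3, 2-bromo-1,3,5-trimethoxy-4-methylbenzene (2.2 equiv); 4, bis[(pinacolato)boryl]methane (1.0 equiv)
Product: 5, bis(2,4,6-trimethoxy-3-methylphenyl)methane (achiral)
Conditions: Pd[P(t-Bu)3]2 (5 mol %), 8 M aq KOH (6 equiv), 1,4-dioxane, degassed, rt then 90 °C
Reagents that add atoms: bis[(pinacolato)boryl]methane, CC1(C)OB(CB2OC(C)(C)C(C)(C)O2)OC1(C)C (the CH2 bridge)
Why: Twofold Suzuki–Miyaura coupling of a 1,1-diborylalkane, a known way to make symmetrical diarylmethanes: the α-boryl group speeds transmetalation of the hydroxide-borate so the first arylation gives ArCH2Bpin at rt, this benzylic boronate couples with a second ArBr on heating, and because each arene has exactly one reactive site no oligomers can form.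

**Step 3** (one pot, two stages)
Reactants: 5, bis(2,4,6-trimethoxy-3-methylphenyl)methane; 6, butanoyl chloride
Product: 8, methylenebis(aspidinol) = bis(3-butanoyl-2,4-dihydroxy-6-methoxy-5-methylphenyl)methane (achiral), via 7, bis(3-butanoyl-2,4,6-trimethoxy-5-methylphenyl)methane, not isolated
Conditions: PrCOCl (2.4 equiv)/AlCl3 (2.5 equiv) pre-mixed, CH2Cl2, add 5 at −20 → 0 °C; then BCl3 (1 M in CH2Cl2, 8 equiv), 0 °C → rt; MeOH then 1 M HCl
Reagents that add atoms: butanoyl chloride, CCCC(=O)Cl (both C4 acyl groups)
Why: Friedel–Crafts acylation can only occur at the single free C–H on each ring (flanked by two OMe groups), and the new ketone then directs chelation-controlled Lewis-acid demethylation: BCl3 bound to the C=O cleaves only the two OMe groups ortho to it through six-membered boron chelates, leaving the para OMe, which is exactly the aspidinol pattern.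

## Compound list

1 | 2,4,6-trimethoxytoluene (1,3,5-trimethoxy-2-methylbenzene) | Cc1c(OC)cc(OC)cc1OC | starting material
2 | N-bromosuccinimide | O=C1CCC(=O)N1Br | starting material (reagent)
3 | 2-bromo-1,3,5-trimethoxy-4-methylbenzene | Cc1c(OC)cc(OC)c(Br)c1OC | intermediate
4 | bis[(pinacolato)boryl]methane | CC1(C)OB(CB2OC(C)(C)C(C)(C)O2)OC1(C)C | starting material
5 | bis(2,4,6-trimethoxy-3-methylphenyl)methane | Cc1c(OC)cc(OC)c(Cc2c(OC)cc(OC)c(C)c2OC)c1OC | intermediate
6 | butanoyl chloride | CCCC(=O)Cl | starting material
7 | bis(3-butanoyl-2,4,6-trimethoxy-5-methylphenyl)methane | CCCC(=O)c1c(OC)c(C)c(OC)c(Cc2c(OC)c(C(=O)CCC)c(OC)c(C)c2OC)c1OC | intermediate (not isolated)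
8 | methylenebis(aspidinol), bis(3-butanoyl-2,4-dihydroxy-6-methoxy-5-methylphenyl)methane | CCCC(=O)c1c(O)c(C)c(OC)c(Cc2c(O)c(C(=O)CCC)c(O)c(C)c2OC)c1O | target

## Summary

Total steps: 3. Longest linear sequence: 3 (1 → 3 → 5 → 8). No stereocentres to set.

Steps most likely to fail, ranked (the route has only three steps):

1. **Step 3 (highest risk).** The electron-rich diarylmethane 5 may undergo acid-induced ipso-protonation or ipso-acylation (retro-Friedel–Crafts scrambling) before acylation deactivates it. BCl3 may also stop at one ortho-OMe per ring, or cleave the twisted, di-ortho-substituted para-OMe as well.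
   Fallback: change the order and the hydroxyl-differentiation logic. Acylate 1 first to 1-(2,4,6-trimethoxy-3-methylphenyl)butan-1-one, brominate its one free position, and run the double Suzuki on that bromo ketone to reach 7 without exposing an electron-rich diarylmethane to Lewis acid. Then strip all six methyls with BBr3 and re-methylate only the two para-OH groups (the only non-chelated, most acidic hydroxyls) with 2 equiv TMSCHN2 or Me2SO4/K2CO3.

2. **Step 2.** The coupling partners carry four ortho oxygens in total, so oxidative addition and the second transmetalation may be slow. Protodeboronation of the ArCH2Bpin intermediate (giving 1,3,5-trimethoxy-2,4-dimethylbenzene) and hydrodebromination are the likely side reactions.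
   Fallback: drop palladium and invert the polarity. Lithiate 1 between two OMe groups (n-BuLi/TMEDA), add 0.5 equiv ethyl formate to give the bis-aryl carbinol, and deoxygenate by ionic hydrogenation (Et3SiH/TFA) to 5.

3. **Step 1 (low risk).** Dibromination, or difficult separation of 3 from unreacted 1.
   Fallback: replace SEAr by deprotonative metalation. Lithiate 1 and quench with I2 to get the mono-iodide only (one metalation per molecule), or skip the halide entirely through the lithiation/formate route above.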